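**Strategy.** Numbering: ring C1 (carbinol carrying the crotonoyl group), C5 (angelate), C6 (lactone O), C7, C8 (CH2), C9 (CHOH), C10 (CHMe); lactone C11–C13. Everything rests on a (4+3) disconnection of the cycloheptane. 3-Furylacetic acid supplies C5–C8 and the C5 oxygen; a chiral 1-alkoxy-2-(silylmethyl)allyl cation, made from a 2-(trimethylsilylmethyl)acrolein acetal, supplies C9–C10–C1. Their cycloaddition forms C8–C9 and C1–C5 in one operation and dearomatizes the furan. The step exploits the 1,4-relationship of the C5 oxygen and C8 across the seven-membered ring: the temporary C8–O bridge gives a rigid 8-oxabicyclo[3.2.1]octene whose bridge face controls C1, C6, C7 and C10; SmI2 later cuts the bridge.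

Key step: step 3

Remark (descriptors): β is the face of the seven-membered ring that carries the C5 oxygen (the oxygen-bridge face of the bicycles); α is the opposite face.

Remark (assumption): step 3 relies on whichever enantiomer of 1-phenylethanol induces the absolute series drawn, to be established on the first run; the cycloadducts are diastereomers and separable, as are those of the oxyallyl fallback. In that fallback the (R)-1-phenylethyl group is assumed to induce the series drawn, and the (S)-alcohol would be used in the same way if the induction proved opposite.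

## Route

Step 1
Reactants: 1 2-bromo-3,3-diethoxyprop-1-ene; 2 1-phenylethanol (one antipode)
Product: 3 2-bromo-3,3-bis(1-phenylethoxy)prop-1-ene
Conditions: 2 (2.2 equiv), PPTS (cat.), cyclohexane, 70 °C, EtOH distilled off
Reagents that add atoms: none
Why: Acid-catalysed transacetalization driven by removal of ethanol; the acetal carbon carries two identical alkoxy groups, so no new stereocentre arises.

Step 2
Reactants: 3 2-bromo-3,3-bis(1-phenylethoxy)prop-1-ene
Product: 4 3,3-bis(1-phenylethoxy)-2-[(trimethylsilyl)methyl]prop-1-ene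
Conditions: Me3SiCH2MgCl, Pd(PPh3)4 (5 mol%), THF, 60 °C
Reagents that add atoms: (trimethylsilyl)methylmagnesium chloride, C[Si](C)(C)C[Mg]Cl
Why: Kumada–Corriu cross-coupling of the vinyl bromide with the silylmethyl Grignard reagent under zerovalent palladium catalysis gives the allylsilane, the acetal being inert to the Grignard reagent.

Step 3
Reactants: 5 2-(furan-3-yl)acetic acid; 4 3,3-bis(1-phenylethoxy)-2-[(trimethylsilyl)methyl]prop-1-ene
Product: 8 bicyclic acid 2-[3-methylidene-2-(1-phenylethoxy)-8-oxabicyclo[3.2.1]oct-6-en-6-yl]acetic acid (C1 ether α), via furylacetic silyl ester 6 (not isolated), via bicyclic silyl ester 7 (not isolated)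
Conditions: 5 (1.5 equiv), (Me3Si)2NH (0.6 equiv per acid), CH2Cl2, 40 °C, then evaporation; 4 added slowly, Me3SiOTf (0.2 equiv), CH2Cl2, −78 °C; pyridine quench, aqueous work-up
Reagents that add atoms: none
Why: Me3SiOTf ionizes the acetal to the 1-alkoxy-2-(silylmethyl)allyl cation, whose unsubstituted terminus bonds to furan C2, the more nucleophilic α-position of a 3-alkylfuran (C8–C9), and whose alkoxy-bearing terminus then bonds to furan C5 (C1–C5) while the charge at the central carbon is held by the β-silyl group, loss of which leaves the C10 methylene and returns the silyl triflate. The closest known reaction type is the (4+3) cycloaddition of alkoxy-substituted 2-(silylmethyl)allyl cations and of heteroatom-substituted oxyallyl cations with furans. The second bond formation, 7-exo-trig with respect to the C5=O+ unit of the furanium ion, closes the cycloheptene and with the same bond the oxygen-bridged oxane ring, in a compact arrangement that leaves the alkoxy group equatorial (α). C1 is set by the 1-phenylethyl group (in the hand that leads to the series drawn), which shields one face of the planar cation, and the bridgeheads C5 and C8 follow from it because the furan reacts suprafacially through both α-carbons. The step needs (4+3) over (4+2) periselectivity, C2-first regioselectivity and ring closure faster than rearomatization; these are secured by the β-silicon effect, by the donor 3-substituent of the furan, and by slow addition of 4 to excess furan at −78 °C in a non-nucleophilic solvent.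

Step 4
Reactants: 8 bicyclic acid
Product: 9 iodolactone (γ-lactone from C12 to the C6 oxygen, α-fused; iodine on C7, β)
Conditions: I2, NaHCO3, MeCN, 0 °C → rt, dark
Reagents that add atoms: iodine, II
Why: Iodolactonization: the iodonium ion forms on the β face of the strained C6=C7 bond and the tethered carboxylate opens it at C6 from the α face (5-endo, equilibrating conditions that favour the γ- over the β-lactone), which places the C6 oxygen and the C7 side chain both α.

Step 5
Reactants: 9 iodolactone
Product: 10 bicyclic γ-lactone (cis-fused on the α face, H6 and H7 β)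
Conditions: Bu3SnH, AIBN (cat.), toluene, 80 °C
Reagents that add atoms: none
Why: Radical chain dehalogenation; the tertiary C7 radical takes hydrogen on the β face because the lactone ring is tied to the α face, so the cis ring fusion is kept.

Step 6
Reactants: 10 bicyclic γ-lactone
Product: 11 9β-hydroxy lactone (allylic alcohol)
Conditions: SeO2 (0.5 equiv), t-BuOOH, CH2Cl2, rt
Reagents that add atoms: selenium dioxide, O=[Se]=O; tert-butyl hydroperoxide, CC(C)(C)OO
Why: Allylic oxidation (ene reaction, then [2,3]-sigmatropic shift) of the 1,1-disubstituted alkene occurs at the ring CH2 (C9) and not at the alkoxy-bearing CH (C1), on the open β face, and returns the exocyclic alkene; the C9 configuration is of no consequence.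

Step 7
Reactants: 11 9β-hydroxy lactone
Product: 12 9β-triethylsilyl ether
Conditions: Et3SiCl, imidazole, DMF, 0 °C → rt
Reagents that add atoms: chlorotriethylsilane, CC[Si](Cl)(CC)CC
Why: Silylation of the only hydroxyl group keeps the C9 oxygen out of the oxidation in step 9.

Step 8
Reactants: 12 9β-triethylsilyl ether
Product: 13 alcohol (1α-hydroxy, 10α-methyl with H10 β, 9β-silyloxy)
Conditions: H2 (1 atm), Pd(OH)2/C, EtOAc, rt
Reagents that add atoms: none
Why: Heterogeneous hydrogenation adds H2 to the exocyclic alkene from the β face (the α face is closed by the lactone), which sets C10 with the methyl α, and hydrogenolysis of the benzylic ether frees the C1 hydroxyl.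

Step 9
Reactants: 13 alcohol
Product: 14 C1 ketone
Conditions: Dess–Martin periodinane, NaHCO3, CH2Cl2, 0 °C → rt
Reagents that add atoms: none
Why: Dess–Martin oxidation of the only free alcohol under buffered, non-basic conditions gives the C1 ketone without epimerizing C10.

Step 10
Reactants: 15 but-2-yn-1-ol
Product: 16 1-methoxybut-2-yne
Conditions: NaH, MeI, THF, 0 °C → rt
Reagents that add atoms: iodomethane, CI
Why: Williamson ether synthesis on the primary propargylic alkoxide.

Step 11
Reactants: 16 1-methoxybut-2-yne
Product: 17 1-methoxybuta-1,2-diene (racemic)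
Conditions: KOt-Bu (0.1 equiv), DMSO, rt, then distillation
Reagents that add atoms: none
Why: Base-catalysed propargyl–allenyl prototropic isomerization gives the alkoxyallene, which is distilled off before it can isomerize further to the conjugated diene.

Step 12
Reactants: 17 1-methoxybuta-1,2-diene; 14 C1 ketone
Product: 19 tertiary carbinol (1α-hydroxy, 1β-(1-methoxybuta-1,2-dien-1-yl); allene-axis epimers), via lithiated methoxyallene 18 (not isolated)
Conditions: 17 (1.5 equiv), n-BuLi, THF, −40 °C; then 14, −78 °C; aq. NH4Cl
Reagents that add atoms: none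
Why: α-Lithiation of the alkoxyallene and 1,2-addition of this small sp2 organolithium to the ketone from the β face (the α face is closed by the lactone and the C10 methyl) sets C1 with the hydroxyl α, the ketone reacting faster than the lactone at −78 °C; the two allene-axis epimers converge in step 20.

Step 13
Reactants: 19 tertiary carbinol
Product: 21 amino diol (C11 CH2NMe2, 9β-hydroxy; C11 epimers), via silylated Mannich base 20 (not isolated)
Conditions: LiN(i-Pr)2 (2.5 equiv), THF, −78 °C; CH2=NMe2+ I−, −78 → 0 °C; then Bu4NF, 0 °C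
Reagents that add atoms: N,N-dimethylmethyleneiminium iodide, C=[N+](C)C.[I-]
Why: Mannich reaction of the lactone lithium enolate with the iminium salt (the tertiary hydroxyl is carried as its alkoxide) installs C13 as a masked methylene and fluoride then removes the silyl ether; the C11 centre is destroyed in step 19.

Step 14
Reactants: 21 amino diol
Product: 22 C9 ketone
Conditions: Dess–Martin periodinane, NaHCO3, CH2Cl2, 0 °C
Reagents that add atoms: none
Why: Dess–Martin oxidation of the only secondary alcohol gives the C9 ketone; the tertiary alcohol, the amine and, under buffering, the allenyl ether are untouched.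

Step 15
Reactants: 22 C9 ketone
Product: 23 monocyclic hydroxy ketone (5β-hydroxy, C8 H2, C9 ketone)
Conditions: SmI2 (2.5 equiv), MeOH (4 equiv), THF, −78 °C
Reagents that add atoms: none
Why: SmI2 reductive cleavage of the α-alkoxy ketone (ketyl at C9, expulsion of the bridge oxygen from C8, protonation of the samarium enolate at C8) opens the bridge, leaves C8 as CH2 and frees the C5 hydroxyl; no other group is reducible under these conditions.

Step 16
Reactants: 23 monocyclic hydroxy ketone
Product: 24 triol (9β-hydroxy, anti to the 1α-hydroxyl)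
Conditions: Me4NBH(OAc)3, MeCN/AcOH, −30 °C
Reagents that add atoms: none
Why: Evans–Saksena reduction: the borohydride bound to the tertiary C1 hydroxyl (α) delivers hydride to the α face of the C9 ketone through a six-membered transition state, giving the 1,3-anti diol with C9–OH β; the weakly acidic medium at low temperature should spare the enol ether.

Step 17
Reactants: 24 triol
Product: 25 9β-triethylsilyl ether
Conditions: Et3SiCl, imidazole, CH2Cl2, −20 °C
Reagents that add atoms: chlorotriethylsilane, CC[Si](Cl)(CC)CC
Why: Selective silylation of the least hindered hydroxyl (C9) over the neopentyl-type C5 hydroxyl and the tertiary C1 hydroxyl.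

Step 18
Reactants: 25 9β-triethylsilyl ether; 26 angelic acid ((Z)-2-methylbut-2-enoic acid)
Product: 28 5β-angelate, via mixed anhydride 27 (not isolated)
Conditions: 26, 2,4,6-Cl3C6H2COCl, Et3N, toluene, rt; then 25, 75 °C
Reagents that add atoms: none
Why: Yamaguchi-type esterification through the mixed anhydride, run without a nucleophilic catalyst, acylates the secondary C5 hydroxyl without Z-to-E isomerization of the angelate; the tertiary C1 hydroxyl is inert.

Step 19
Reactants: 28 5β-angelate
Product: 30 α-methylene lactone (allenyl ether and 9-silyl ether still in place), via ammonium iodide 29 (not isolated)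
Conditions: MeI, MeCN, rt; then aq. NaHCO3, rt
Reagents that add atoms: none
Why: Exhaustive N-methylation followed by E1cB (Hofmann-type) elimination of trimethylamine from the β-ammonio lactone unveils the α-methylene lactone under nearly neutral conditions.

Step 20
Reactants: 30 α-methylene lactone
Product: 31 CNP0149130.1 (target)
Conditions: 1 M HCl, THF, 0 °C → rt
Reagents that add atoms: water, O
Why: Acid hydrolysis of the alkoxyallene (protonation at the central carbon, addition of water to the allyl-stabilized oxocarbenium ion, loss of methanol) gives the α'-hydroxy (E)-enone under thermodynamic control, and the triethylsilyl ether is cleaved in the same medium.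

## Compound list

1 | 2-bromo-3,3-diethoxyprop-1-ene | C=C(Br)C(OCC)OCC | starting material
2 | 1-phenylethanol (single enantiomer; hand of the 1-phenylethyl group not drawn in 2–4 and 7–12) | CC(O)c1ccccc1 | starting material
3 | 2-bromo-3,3-bis(1-phenylethoxy)prop-1-ene | C=C(Br)C(OC(C)c1ccccc1)OC(C)c1ccccc1 | intermediate
4 | 3,3-bis(1-phenylethoxy)-2-[(trimethylsilyl)methyl]prop-1-ene | C=C(C[Si](C)(C)C)C(OC(C)c1ccccc1)OC(C)c1ccccc1 | intermediate
5 | 2-(furan-3-yl)acetic acid | OC(=O)Cc1ccoc1 | starting material
6 | trimethylsilyl 2-(furan-3-yl)acetate | C[Si](C)(C)OC(=O)Cc1ccoc1 | intermediate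
7 | trimethylsilyl ester of acid 8 | C[Si](C)(C)OC(=O)CC1=C[C@H]2[C@@H](OC(C)c3ccccc3)C(=C)C[C@@H]1O2 | intermediate
8 | 2-[3-methylidene-2-(1-phenylethoxy)-8-oxabicyclo[3.2.1]oct-6-en-6-yl]acetic acid (O bridge C5–C8 β, C1 ether α, C10=CH2, C6=C7 with CH2CO2H on C7) | OC(=O)CC1=C[C@H]2[C@@H](OC(C)c3ccccc3)C(=C)C[C@@H]1O2 | intermediate
9 | iodolactone (lactone O on C6 α, C11 on C7 α, iodine on C7 β) | O=C1C[C@@]2(I)[C@@H](O1)[C@H]3[C@@H](OC(C)c4ccccc4)C(=C)C[C@@H]2O3 | intermediate
10 | bicyclic γ-lactone (cis-fused on the α face) | O=C1C[C@H]2[C@@H](O1)[C@H]3[C@@H](OC(C)c4ccccc4)C(=C)C[C@@H]2O3 | intermediate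
11 | 9β-hydroxy lactone | O=C1C[C@H]2[C@@H](O1)[C@H]3[C@@H](OC(C)c4ccccc4)C(=C)[C@H](O)[C@@H]2O3 | intermediate
12 | 9β-triethylsilyl ether of 11 | O=C1C[C@H]2[C@@H](O1)[C@H]3[C@@H](OC(C)c4ccccc4)C(=C)[C@H](O[Si](CC)(CC)CC)[C@@H]2O3 | intermediate
13 | 1α-hydroxy-10α-methyl-9β-(triethylsilyloxy) lactone | O=C1C[C@H]2[C@@H](O1)[C@H]3[C@@H](O)[C@@H](C)[C@H](O[Si](CC)(CC)CC)[C@@H]2O3 | intermediate
14 | C1 ketone of 13 | O=C1C[C@H]2[C@@H](O1)[C@H]3C(=O)[C@@H](C)[C@H](O[Si](CC)(CC)CC)[C@@H]2O3 | intermediate
15 | but-2-yn-1-ol | CC#CCO | starting material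
16 | 1-methoxybut-2-yne | CC#CCOC | intermediate
17 | 1-methoxybuta-1,2-diene (racemic) | CC=C=COC | intermediate
18 | 1-lithio-1-methoxybuta-1,2-diene | CC=C=C([Li])OC | intermediate
19 | tertiary carbinol: 1α-hydroxy-1β-(1-methoxybuta-1,2-dien-1-yl), 9β-silyloxy (allene-axis epimers) | O=C1C[C@H]2[C@@H](O1)[C@H]3[C@](O)(C(OC)=C=CC)[C@@H](C)[C@H](O[Si](CC)(CC)CC)[C@@H]2O3 | intermediate
20 | C11-(dimethylaminomethyl) derivative of 19 (C11 epimers) | O=C1C(CN(C)C)[C@H]2[C@@H](O1)[C@H]3[C@](O)(C(OC)=C=CC)[C@@H](C)[C@H](O[Si](CC)(CC)CC)[C@@H]2O3 | intermediate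
21 | amino diol: 20 without the silyl group (9β-hydroxy) | O=C1C(CN(C)C)[C@H]2[C@@H](O1)[C@H]3[C@](O)(C(OC)=C=CC)[C@@H](C)[C@H](O)[C@@H]2O3 | intermediate
22 | C9 ketone of 21 | O=C1C(CN(C)C)[C@H]2[C@@H](O1)[C@H]3[C@](O)(C(OC)=C=CC)[C@@H](C)C(=O)[C@@H]2O3 | intermediate
23 | monocyclic hydroxy ketone (5β-hydroxy, C8 H2, C9 ketone) | O=C1C(CN(C)C)[C@H]2[C@@H](O1)[C@H](O)[C@](O)(C(OC)=C=CC)[C@@H](C)C(=O)C2 | intermediate
24 | triol (5β-, 1α-, 9β-hydroxy) | O=C1C(CN(C)C)[C@H]2[C@@H](O1)[C@H](O)[C@](O)(C(OC)=C=CC)[C@@H](C)[C@H](O)C2 | intermediate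
25 | 9β-triethylsilyl ether of 24 | O=C1C(CN(C)C)[C@H]2[C@@H](O1)[C@H](O)[C@](O)(C(OC)=C=CC)[C@@H](C)[C@H](O[Si](CC)(CC)CC)C2 | intermediate
26 | angelic acid | O=C(O)/C(C)=C\C | starting material
27 | angelic 2,4,6-trichlorobenzoic anhydride | O=C(OC(=O)c1c(Cl)cc(Cl)cc1Cl)/C(C)=C\C | intermediate
28 | 5β-angelate of 25 | O=C1C(CN(C)C)[C@H]2[C@@H](O1)[C@H](OC(=O)/C(C)=C\C)[C@](O)(C(OC)=C=CC)[C@@H](C)[C@H](O[Si](CC)(CC)CC)C2 | intermediate
29 | trimethylammonium iodide of 28 | O=C1C(C[N+](C)(C)C)[C@H]2[C@@H](O1)[C@H](OC(=O)/C(C)=C\C)[C@](O)(C(OC)=C=CC)[C@@H](C)[C@H](O[Si](CC)(CC)CC)C2.[I-] | intermediate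
30 | α-methylene lactone with allenyl ether and 9β-silyl ether | O=C1C(=C)[C@H]2[C@@H](O1)[C@H](OC(=O)/C(C)=C\C)[C@](O)(C(OC)=C=CC)[C@@H](C)[C@H](O[Si](CC)(CC)CC)C2 | intermediate
31 | CNP0149130.1 | C=C1C(=O)O[C@@H]2[C@H]1C[C@@H](O)[C@H](C)[C@@](O)(C(=O)/C=C/C)[C@H]2OC(=O)/C(C)=C\C | target

## Step count and risks

Total step count: 20. Longest linear sequence: 18 (steps 1–9 and 12–20).

**Step 3 (key step).** The first bond may form at the alkoxy-bearing terminus or at furan C5, so that the regiochemistry is scrambled. The furanium ion may also rearomatize by proton loss or close to the (4+2) adduct, and the auxiliary may shield the cation face poorly. The fallback changes the cation to a 2-siloxyallyl (oxyallyl) cation, for which the (4+3) mode is the rule, and brings in the methylene afterwards. 1,1-Dimethoxypropan-2-one is transacetalized by the method of step 1 to the keto acetal F1, using (R)-1-phenylethanol (F8). LiN(i-Pr)2 and Me3SiCl convert F1 into the silyl enol ether F2. F2 and silyl ester 6 with catalytic Me3SiOTf at −78 °C should give the keto silyl ester F3; as for other heteroatom-substituted oxyallyl cations, the alkoxy-bearing terminus is expected on the furan carbon remote from the side chain. Aqueous work-up gives the keto acid F4, and any regioisomer is removed at this stage. Wittig methylenation of F4 (Ph3P=CH2, 2.5 equiv) gives the acid F9, which enters step 4 in place of 8.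

**Step 12.** Enolization of the flanked C1 ketone or attack on the lactone may outrun 1,2-addition, and the syn-axial 9β-silyloxy group crowds the β face. The fallback removes that group first, so that the reagent meets a small lithium alkoxide that can also hold it on the β face. Starting from 14, buffered HF·pyridine gives the hydroxy ketone F5. Three equivalents of 18 at −78 °C then give the diol F6. The Mannich reaction of step 13, run without the fluoride stage, returns to 21.

**Step 18.** Acylation of the neopentyl-type C5 hydroxyl may be too slow, and heating may isomerize the angelate to the tiglate. The fallback builds the Z-alkene on the substrate instead. Starting from 25, 2-[bis(2,2,2-trifluoroethoxy)phosphoryl]propanoic acid with EDC and DMAP gives the phosphonate F7. Still–Gennari olefination of F7 with acetaldehyde (KN(SiMe3)2, 18-crown-6, THF, −78 °C) returns to 28.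

## Further compounds

F1 | step 3 | 1,1-bis[(R)-1-phenylethoxy]propan-2-one | CC(=O)C(O[C@H](C)c1ccccc1)O[C@H](C)c1ccccc1
F2 | step 3 | 2-(trimethylsilyloxy)-3,3-bis[(R)-1-phenylethoxy]prop-1-ene | C=C(O[Si](C)(C)C)C(O[C@H](C)c1ccccc1)O[C@H](C)c1ccccc1
F3 | step 3 | trimethylsilyl 2-[3-oxo-2-((R)-1-phenylethoxy)-8-oxabicyclo[3.2.1]oct-6-en-6-yl]acetate | C[Si](C)(C)OC(=O)CC1=C[C@H]2[C@@H](O[C@H](C)c3ccccc3)C(=O)C[C@@H]1O2
F4 | step 3 | 2-[3-oxo-2-((R)-1-phenylethoxy)-8-oxabicyclo[3.2.1]oct-6-en-6-yl]acetic acid | OC(=O)CC1=C[C@H]2[C@@H](O[C@H](C)c3ccccc3)C(=O)C[C@@H]1O2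
F8 | step 3 | (R)-1-phenylethanol (for the oxyallyl fallback) | C[C@@H](O)c1ccccc1
F9 | step 3 | 2-[3-methylidene-2-((R)-1-phenylethoxy)-8-oxabicyclo[3.2.1]oct-6-en-6-yl]acetic acid (from F4) | OC(=O)CC1=C[C@H]2[C@@H](O[C@H](C)c3ccccc3)C(=C)C[C@@H]1O2
F5 | step 12 | 9β-hydroxy C1 ketone (14 without the silyl group) | O=C1C[C@H]2[C@@H](O1)[C@H]3C(=O)[C@@H](C)[C@H](O)[C@@H]2O3
F6 | step 12 | 1α,9β-diol carrying the 1β-(1-methoxybuta-1,2-dien-1-yl) group | O=C1C[C@H]2[C@@H](O1)[C@H]3[C@](O)(C(OC)=C=CC)[C@@H](C)[C@H](O)[C@@H]2O3
F7 | step 18 | 5β-{2-[bis(2,2,2-trifluoroethoxy)phosphoryl]propanoate} of 25 | O=C1C(CN(C)C)[C@H]2[C@@H](O1)[C@H](OC(=O)C(C)P(=O)(OCC(F)(F)F)OCC(F)(F)F)[C@](O)(C(OC)=C=CC)[C@@H](C)[C@H](O[Si](CC)(CC)CC)C2
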